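The numbers in the tables come from a simulation with made-up constants; the scatter is artificial.

Slowness was what I went by: in Tuesday's run the target took 6.00 min to reach its highest reading, 30.1 %, and then fell, so in that run the time of reading mattered.

| setting | Tuesday's | Wednesday's | Monday's | birch | elm | oak | larch | cedar |
|---|---|---|---|---|---|---|---|---|
| substrate | 47 mM | 66 mM | 100 mM | 47 mM (fed, over 1.0 min) | 47 mM (fed, over 10 min) | 47 mM (fed, over 10 min) | 47 mM (in portions, 3, over 10 min) | 47 mM |
| first nucleophile | 49.4 mM | 49.4 mM | 49.4 mM | 49.4 mM | 49.4 mM | 49.4 mM | 49.4 mM | 49.4 mM (fed, over 10 min) |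
| second nucleophile | 56.4 mM | 56.4 mM | 56.4 mM | 56.4 mM | 56.4 mM | 56.4 mM | 56.4 mM | 56.4 mM |
| temperature | 15 °C | 26 °C | 15 °C | 20 °C | 20 °C |  | 20 °C | 20 °C |
| remark | run made earlier | run made earlier | run made earlier | all else is in the flask from the start; the feed brings no volume worth counting | all else is in the flask from the start; the feed brings no volume worth counting | the addition at −10 °C, then warmed to 20 °C; the feed brings no volume worth counting | first portion at the start, last at 10 min | all else is in the flask from the start; the feed brings no volume worth counting |
| time |  |  |  | 12 min | 12 min | 12 min | 12 min | 12 min |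

| run | time / min | target / % |
|---|---|---|
| Tuesday's | 0.833 | 5.5 |
| Tuesday's | 2.50 | 21.2 |
| Tuesday's | 4.00 | 27.7 |
| Tuesday's | 6.00 | 30.1 |
| Tuesday's | 10.0 | 28.2 |
| Tuesday's | 12.0 | 24.6 |
| Wednesday's | 2.00 | 32.4 |
| Wednesday's | 4.00 | 27.3 |
| Wednesday's | 6.00 | 20.1 |
| Wednesday's | 8.00 | 16.6 |
| Wednesday's | 10.0 | 13.0 |
| Wednesday's | 12.0 | 11.4 |
| Monday's | 0.833 | 5.4 |
| Monday's | 2.50 | 18.1 |
| Monday's | 4.00 | 22.5 |
| Monday's | 6.00 | 23.8 |
| Monday's | 10.0 | 17.7 |
| Monday's | 12.0 | 15.6 |

(readings scatter by 0.5 percentage points)

- target is meant together with its idle adduct
- steps under discussion: substrate -> intermediate; first nucleophile + intermediate -> target; second nucleophile + intermediate -> other capture product; second nucleophile -> decomposition product; first nucleophile + target <-> idle adduct; second nucleophile + target -> over-reaction product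

* the flask that comes out highest in amount of target, in percent of the substrate charged, or "all alike" when all lie within 1.5 percentage points (birch / elm / oak / larch / cedar / all alike)
* target at the end, in percent of the substrate charged, birch
* target at the end, in percent of the substrate charged, elm
* target at the end, in percent of the substrate charged, oak
* target at the end, in percent of the substrate charged, larch
* target at the end, in percent of the substrate charged, cedar

I kept the books on substrate, the limiting reagent, with 47 mM charged against 49.4 mM of first nucleophile and 56.4 mM of second nucleophile. Each mole entered as substrate, passed to intermediate, and was credited to target or to other capture product. Target could then be debited to over-reaction product, at one mole of second nucleophile each. That charge exceeds the substrate by 9.40 mM, so the ledger permits every mole of target to be debited, provided decomposition product took less than that margin, and I expected the books to close on over-reaction product. So I looked to the clock for the answer at 12 min.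

Monday's run, with 100 mM of substrate, also read highest at 6.00 min, so I took the clock as little tied to the charge. Wednesday's, at 26 °C, read highest at 2.00 min, its first reading, so its peak could lie earlier. Interpolating the logarithm of these sampled times gave 3.64 min at 20 °C. I called this the peak time, the warm minutes from the entry of substrate to the highest target.

I then divided the mean warm age of the substrate at reading by it. Birch gave 3.16, cedar 3.30, elm and larch 1.92, and oak 0.549, its cold minutes uncounted. Tuesday's curve at the same ratios put oak midway between 21.2 % and 27.7 %, and elm and larch near 24.6 %. Tuesday's readings ended at a ratio of 2.00, lower than birch's and cedar's, so I turned to Wednesday's curve, which put birch and cedar near 20.1 %. Oak and elm came out level, and I put oak first, since its uncounted cold minutes, 10 min of them and more than its warm ones, could push it a little further up the rise.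

The forecast differed: it named elm, with birch 21 %, elm 34 %, oak 28 %, larch 32 % and cedar 12 %, saying of oak “little reacts in the cold”. The flasks gave birch 19.4 %, elm 26.3 %, oak 28.0 %, larch 22.1 % and cedar 23.6 %, so oak came highest.

    substrate → intermediate (k = 0.00630 /s, Ea = 79.0 kJ/mol)
    first nucleophile + intermediate → target (k = 0.590 /M/s, Ea = 62.0 kJ/mol)
    second nucleophile + intermediate → other capture product (k = 0.0210 /M/s, Ea = 60.0 kJ/mol)
    second nucleophile → decomposition product (k = 9.40 × 10⁻⁶ /s, Ea = 99.0 kJ/mol)
    first nucleophile + target ⇌ idle adduct, settled at all times (K = 12.0 /M, ΔH = 19.0 kJ/mol)
    second nucleophile + target → over-reaction product (k = 0.130 /M/s, Ea = 51.0 kJ/mol)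
    (constants at 20 °C)

In oak, at a ratio of 0.549, half of the over-reaction turnover up to 12 min came by 11.4 min, after the warming at 10 min, and at the end substrate stood at 44.9 %, intermediate at 16.1 % and over-reaction product at 9.10 %. The same flask read at 50 min had 11.0 peak times behind it, and there substrate stood at 0 %, over-reaction product at 91.2 % and target at 2.03 %.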